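## Structural features

The target is a germacranolide: a cyclodeca-1(10),4-diene whose C6–C7 edge is trans-fused to an α-methylene-γ-butyrolactone (O6–C12(=O)–C11(=C13H2)–C7). Both ring alkenes are trisubstituted with the ring carbons cis (C2/C9 across C1=C10, C3/C6 across C4=C5); the exocyclic carbons C14 (CHO) and C15 (CH2OAc) lie trans to C2 and C6, so both alkenes are formally E. Three contiguous stereocentres, C6 (R), C7 (R) and C8 (S), sit on one edge of the ring, and O8 carries an (S)-2-methylbutanoate with its own epimerisable α-centre. The fragile groups are the α-methylene lactone (Michael acceptor), the C14 enal, the allylic C15 acetate and the allylic lactone C6–O bond. O8 stands 1,4 to both C12 and C14, so a free C8 hydroxyl beside a carbonyl at either carbon closes a five-membered lactol or lactone. The real difficulty is to close a ten-membered ring holding two ring-cis trisubstituted alkenes, to control the C6/C7/C8 triad, and to keep four oxygenated positions (C12, C14, C15, O8) distinguishable to the end. The key step uses the fact that the C6 carbinol next to C7, which bears the C11=C13 methylene, is a homoallylic alcohol. This is the retron of a [2,3]-Wittig shift of an O6–C13 allyl ether, so the ten-membered carbocycle arises by contraction of the 13-membered ring O6–C13–C11=C7–C8–C9–C10=C1–C2–C3–C4=C5–C6.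

## Logic of the disconnections

39 ⇒ 38 ⇒ 37 ⇒ 35 + 36 ⇒ 34 ⇒ 33. The C14 aldehyde is lowered to a silylated alcohol, and the C8 ester and C15 acetate C–O bonds are cut. None of these groups survives an organolithium, so they go on last. The order is acetate, then C8 ester, then C14 oxidation, because a free O8 beside a C14 carbonyl would close a hemiacetal. The gain is a tris-silyl lactone. The demand is two silyl tiers (TBS on O8 and O15 removed together, TBDPS on O14 surviving), primary-selective acetylation of 34, and esterification without epimerising 36.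

33 ⇒ 30 ⇒ 29. The lactone O6–C12 bond is cut and C12 is lowered to a primary alcohol. A 2-methylene-1,4-diol lactonises oxidatively, so C12 can travel as a base-inert CH2O–silyl group. The demand is removal of the triethylsilyl group on O12 beside TBS and TBDPS ethers, an oxidant that touches only the primary alcohol and the lactol, and O8 kept protected so that only O6 can trap the C12 aldehyde.

29 ⇒ 27. C6–C7 is cut, O6–C13 is re-formed and the C11=C13 alkene returns to C7=C11 (retro-[2,3]-Wittig). This replaces a ten-membered C–C closure by a 13-membered etherification and sets C6 and C7 in one event from one stereocentre (C8) and one alkene geometry. The demand is lithiation at C6H2, C13 trans to C8 in 27, and face selection at C7 by C8.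

27 ⇒ 26 ⇒ 25 ⇒ 23. The O6–C13 ether bond is cut (Williamson). The electrophile is a primary allylic carbon and the C6 alkoxide is remote from every silyl group, so no silyl transfer can interfere. The gain is an open chain. The demand is activation of C13–OH without touching the O12 silyl ether, and late unmasking of O6 beside four silyl ethers.

23 ⇒ 22 ⇒ 21 ⇒ 19 ⇒ 17 + 18 + 20. C7=C11 is cut by olefination and C11–C12 by cross-coupling. The geometry is the crux: a stabilised α-iodo ylide places the ester carbon (future C13) trans to C8 and iodine cis, and coupling with retention puts C12 where the iodine was. The demand is Z-selective iodo-olefination, and reduction of C13 only after O12 is silylated, so the two CH2O arms are never equivalent.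

17 ⇒ 16 ⇒ 15 ⇒ 13 ⇒ 12 ⇒ 8 + 11. C1=C10 is cut by a Horner–Wadsworth–Emmons reaction, with O8 and C14 tied in a γ-lactone. The lactone phosphonate delivers C2 trans to C14; reduction frees O14 (primary) and O8 (secondary), which are then told apart by size. The demand is E-selectivity and removal of the 3,4-dimethoxybenzyl ether on O7 beside the 4-methoxybenzyl ether on O6.

11 ⇒ 10 + 1, and 10 ⇒ 9. C9–C10 is cut: the phosphonoacetate anion opens the epoxide at its CH2 terminus and the alkoxide lactonises. C8 comes unchanged from 9. The demand is terminal regioselectivity.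

8 ⇒ 7 ⇒ 6 ⇒ 5 ⇒ 3 + 4, and 3 ⇒ 1 + 2. C4=C5 is cut by a Horner–Wadsworth–Emmons reaction and C3–C4 by alkylation. The ester (future C15) falls trans to C6, which is the geometry needed, and C15 is oxygenated from the start. The demand is E-selectivity and unmasking of the C1 acetal beside a primary allylic silyl ether.

## Other disconnections considered

Alternative 1: The cut is the C1/C6 ring-fusion alkene of the hexahydronaphthalene A1; ozonolysis would open it to the cyclodecenedione A2. In its favour, the ten-membered ring needs no macrocyclisation, the starting material is aromatic, and C7/C8 are set on a six-membered ring. On ring formation this is better than the chosen plan. Against it, A2 is far from the target in functionality. C15 is an unoxidised methyl. The alkene sits at C3/C4 and must move to C4/C5 with defined geometry. The C6 ketone must become the (R)-carbinol in a flexible ring. The C1 ketone and C10 ester must become the C1=C10 enal. C13 is missing. A 1,6-diketone in a ten-membered ring also invites transannular aldol reaction, and ozone must discriminate a tetra- from a trisubstituted alkene. Mechanistically the cleavage creates no stereocentre, whereas the Wittig shift sets two. In step economy the short ring synthesis would be outweighed by the long correction of oxidation pattern.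

Alternative 2: The cut is C7–C8; an allylmetal made from the bromomethyl butenolide A3 (In or CrCl2, divalent chromium) would add through C7 to the C8 aldehyde to give A4. In its favour, one step closes the ring, makes two stereocentres and reveals the finished α-methylene lactone, with the C15 acetate already in place. Only acylation, desilylation and oxidation would follow, so after ring closure it is better than the chosen plan in step economy. The allylic transposition that creates C11=C13 is the same logic as in the chosen plan, an equal point. Against it, C6 in A3 is a γ-butenolide stereocentre that is both allylic and acidic. The C8 carbinol configuration would be decided by aldehyde face selection in a ten-membered transition state with no adjacent control element. A direct ten-membered C–C closure is entropically harder than a 13-membered etherification. The chosen plan fixes C8 from the chiral pool and uses it to steer C7; this plan fixes C6 and must create C8, and a free C8 hydroxyl beside the lactone risks migration to the 8,12-lactone.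

Alternative 3: The cut is the C4=C5 alkene; an intramolecular Horner–Wadsworth–Emmons reaction of the phosphonate aldehyde A5 under LiCl/amine conditions would give the diene lactone A6. In its favour, C6, C7 and C8 are all secured from xylose before ring closure, so on stereochemical security it is better than the chosen plan. A ring-cis alkene is also the natural outcome of closing a ten-membered ring by olefination. Against it, the C5 aldehyde in A5 is α to the lactone oxygen and can epimerise or eliminate under base. Ten-membered ring closure competes with dimerisation. A6 still needs α-methylenation of the lactone beside a β-silyloxy group and conversion of the allyl ester into CH2OAc. The C-branched triad from a pentose is long to prepare. In step economy it is roughly equal overall: a longer front end and a comparable end game.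

Key step: step 20

Remarks on the chemistry (one line each):
- Germacrane locants are used for all intermediates; "chain" means the open chain C6–C5=C4(C15)–C3–C2–C1=C10(C14)–C9–C8–C7; TBS = tert-butyldimethylsilyl, TBDPS = tert-butyldiphenylsilyl, TES = triethylsilyl, PMB = 4-methoxybenzyl, DMB = 3,4-dimethoxybenzyl.
- Correction of a descriptor: the C7=C11 alkene that leads to the anti C6/C7 pair has C13 trans to C8; this is the E-crotyl-type geometry but its formal descriptor is Z, because the C12 arm (acetal or CH2OSi) outranks the C13 ring arm.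
- Correction of a name: the group formed on C7 is a 1-substituted ethenyl group (C12 and the =C13H2 on the same carbon C11), not a 2-substituted vinyl group.
- Precursor design change 1: C12 is carried as CH2OTES, not as an aldehyde acetal. An acetal-bearing olefination reagent would lose alkoxide, acetal oxygens next to C13 would steer lithiation there, and acetal hydrolysis would strip a labile O8 silyl ether and open the way to the 8,12-lactone.
- Precursor design change 2: O8 carries TBS (survives unmasking of C12), O14 TBDPS and O15 TBS.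
- Assumption: 2 (used instead of a cyclic acetal so that C1 can be unmasked without acid), 4, 18, 20, 36 and 3,4-dimethoxybenzyl chloride are taken as commercial.

## Steps

Step 1
Reactants: 1 triethyl phosphonoacetate; 2 3-bromo-1,1-dimethoxypropane
Product: 3 ethyl 2-(diethoxyphosphoryl)-5,5-dimethoxypentanoate (racemic)
Conditions: NaH, DMF, 0 °C; then 2, 60 °C (1 in 1.5-fold excess)
Reagents that add atoms: none
Why: C-alkylation of the sodium phosphonoacetate by a primary bromide (malonate-type alkylation) forms C3–C4; excess 1 limits dialkylation and the new stereocentre is destroyed in step 2.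

Step 2
Reactants: 3 ethyl 2-(diethoxyphosphoryl)-5,5-dimethoxypentanoate; 4 2-[(4-methoxybenzyl)oxy]acetaldehyde
Product: 5 ethyl (2E)-2-(3,3-dimethoxypropyl)-4-[(4-methoxybenzyl)oxy]but-2-enoate
Conditions: NaH, THF, 0 °C; then 4, 0 °C → rt
Reagents that add atoms: none
Why: Horner–Wadsworth–Emmons olefination of an α-alkyl phosphonoacetate places the ester (C15) trans to C6 and the C3 chain cis, the C4=C5 geometry of the target; the minor isomer should be separable by chromatography.

Step 3
Reactants: 5 ethyl (2E)-2-(3,3-dimethoxypropyl)-4-[(4-methoxybenzyl)oxy]but-2-enoate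
Product: 6 (2E)-2-(3,3-dimethoxypropyl)-4-[(4-methoxybenzyl)oxy]but-2-en-1-ol
Conditions: i-Bu2AlH, CH2Cl2, −78 °C; aq. potassium sodium tartrate
Reagents that add atoms: none
Why: 1,2-reduction of an enoate to the allylic alcohol by an aluminium hydride; acetal and PMB ether are inert.

Step 4
Reactants: 6 (2E)-2-(3,3-dimethoxypropyl)-4-[(4-methoxybenzyl)oxy]but-2-en-1-ol
Product: 7 tert-butyl{[(2E)-2-(3,3-dimethoxypropyl)-4-[(4-methoxybenzyl)oxy]but-2-en-1-yl]oxy}dimethylsilane
Conditions: TBSCl, imidazole, DMF, 0 °C → rt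
Reagents that add atoms: tert-butyldimethylsilyl chloride, CC(C)(C)[Si](C)(C)Cl
Why: Standard silylation of a primary allylic alcohol; this TBS group on O15 is later removed together with the one on O8.

Step 5
Reactants: 7 tert-butyl{[(2E)-2-(3,3-dimethoxypropyl)-4-[(4-methoxybenzyl)oxy]but-2-en-1-yl]oxy}dimethylsilane
Product: 8 (4E)-4-{[tert-butyl(dimethyl)silyl]oxymethyl}-6-[(4-methoxybenzyl)oxy]hex-4-enal
Conditions: Et3SiOTf, 2,4,6-collidine, CH2Cl2, 0 °C; then H2O
Reagents that add atoms: water, O
Why: Acetal cleavage by a silyl triflate and a hindered pyridine (collidinium N,O-acetal, then hydrolysis) runs under weakly basic conditions, so the primary allylic TBS ether and the PMB ether should survive where aqueous acid would not spare them.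

Step 6
Reactants: 9 (R)-glycidol
Product: 10 (2S)-2-{[(3,4-dimethoxybenzyl)oxy]methyl}oxirane
Conditions: NaH, 3,4-dimethoxybenzyl chloride, Bu4NI (cat.), THF/DMF, 0 °C → rt
Reagents that add atoms: 3,4-dimethoxybenzyl chloride, COc1ccc(CCl)cc1OC
Why: Williamson etherification; the stereocentre (future C8) is untouched, the Payne rearrangement of glycidol alkoxide is degenerate, and the descriptor changes from R to S only through priorities.

Step 7
Reactants: 10 (2S)-2-{[(3,4-dimethoxybenzyl)oxy]methyl}oxirane; 1 triethyl phosphonoacetate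
Product: 11 diethyl [(5S)-5-{[(3,4-dimethoxybenzyl)oxy]methyl}-2-oxooxolan-3-yl]phosphonate (both C3 epimers)
Conditions: NaH, toluene, 0 °C; then 10, 90 °C; AcOH
Reagents that add atoms: none
Why: The phosphonoacetate anion opens the epoxide at its CH2 terminus (SN2, forms C9–C10) and the resulting C8 alkoxide lactonises onto the ethyl ester, the known route from epoxides to α-phosphono-γ-butyrolactones; C8 keeps its configuration because only the terminal carbon is attacked.

Step 8
Reactants: 11 diethyl [(5S)-5-{[(3,4-dimethoxybenzyl)oxy]methyl}-2-oxooxolan-3-yl]phosphonate; 8 (4E)-4-{[tert-butyl(dimethyl)silyl]oxymethyl}-6-[(4-methoxybenzyl)oxy]hex-4-enal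
Product: 12 (3E,5S)-3-[(4E)-4-{[tert-butyl(dimethyl)silyl]oxymethyl}-6-[(4-methoxybenzyl)oxy]hex-4-en-1-ylidene]-5-{[(3,4-dimethoxybenzyl)oxy]methyl}oxolan-2-one
Conditions: KN(SiMe3)2, 18-crown-6, THF, −78 °C; then 8, −78 → 0 °C
Reagents that add atoms: none
Why: Horner–Wadsworth–Emmons olefination of an α-phosphono-γ-lactone gives the E-alkylidene lactone (C2 trans to the C14 carbonyl, cis to C9), which is the C1=C10 geometry of the target; the lactone also masks O8 and C14 together.

Step 9
Reactants: 12 the alkylidene lactone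
Product: 13 (1(10)E,4E,8S)-chain 8,14-diol with O7 DMB; O6 PMB; O15 TBS
Conditions: i-Bu2AlH (excess), CH2Cl2, −78 → −20 °C; aq. potassium sodium tartrate
Reagents that add atoms: none
Why: 1,2-reduction of an α-alkylidene lactone to the 2-alkylidene-1,4-diol; it releases O14 as a primary allylic and O8 as a secondary alcohol.

Step 10
Reactants: 13 the chain 8,14-diol
Product: 15 (1(10)E,4E,8S)-chain with O14 TBDPS; O8 TBS; O15 TBS; O7 DMB; O6 PMB, via mono-TBDPS ether 14 (not isolated)
Conditions: imidazole, DMF; TBDPSCl (1.05 equiv), 0 °C; then TBSCl, 40 °C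
Reagents that add atoms: tert-butyldiphenylsilyl chloride, CC(C)(C)[Si](Cl)(c1ccccc1)c1ccccc1; tert-butyldimethylsilyl chloride, CC(C)(C)[Si](C)(C)Cl
Why: The bulky TBDPS chloride silylates the primary allylic O14 selectively; TBS chloride then caps the secondary O8, giving O14 the most robust silyl group because C14 is unmasked last.

Step 11
Reactants: 15 the fully protected chain
Product: 16 (1(10)E,4E,8S)-chain 7-ol with O8 TBS; O14 TBDPS; O15 TBS; O6 PMB
Conditions: DDQ (1.2 equiv), CH2Cl2/pH 7 phosphate buffer, 0 °C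
Reagents that add atoms: none
Why: Oxidative cleavage of benzyl-type ethers by DDQ is faster for the more electron-rich DMB than for the PMB group, a known selectivity, so O7 should be freed while O6 stays protected.

Step 12
Reactants: 16 the chain 7-ol
Product: 17 (1(10)E,4E,8S)-chain 7-al (α-silyloxy aldehyde) with O8 TBS; O14 TBDPS; O15 TBS; O6 PMB
Conditions: Dess–Martin periodinane, NaHCO3, CH2Cl2, 0 °C → rt
Reagents that add atoms: none
Why: Buffered hypervalent-iodine oxidation gives the α-silyloxy aldehyde without epimerising C8; it is used directly.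

Step 13
Reactants: 17 the chain 7-al; 18 ethyl (triphenylphosphoranylidene)acetate
Product: 19 ethyl ester of the (7(11)Z,8S)-11-iodo chain enoate (ester carbon = C13; I on C11 cis to C8) with O8 TBS; O14 TBDPS; O15 TBS; O6 PMB
Conditions: 18, N-iodosuccinimide, CH2Cl2, −20 °C; then 17, K2CO3, −20 °C → rt
Reagents that add atoms: N-iodosuccinimide, O=C1CCC(=O)N1I
Why: Wittig olefination with the α-iodo stabilised ylide made in the flask places the ester trans to C8 and iodine cis, which fixes C13 trans to C8 as the key step requires.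

Step 14
Reactants: 19 the α-iodo enoate; 20 (tributylstannyl)methanol
Product: 21 ethyl ester of the (7(11)E,8S)-chain enoate with C12 as CH2OH cis to C8 and O8 TBS; O14 TBDPS; O15 TBS; O6 PMB
Conditions: Pd(PPh3)4 (5 mol %), CuI (10 mol %), DMF, 50 °C
Reagents that add atoms: none
Why: Stille coupling (zerovalent palladium, copper co-catalysis) of an α-iodo enoate with the hydroxymethyl stannane proceeds with retention at the alkene, so C12 enters cis to C8.

Step 15
Reactants: 21 the 12-hydroxy enoate
Product: 22 ethyl ester of the (7(11)E,8S)-chain enoate with O12 TES; O8 TBS; O14 TBDPS; O15 TBS; O6 PMB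
Conditions: Et3SiCl, imidazole, CH2Cl2, 0 °C
Reagents that add atoms: triethylsilyl chloride, CC[Si](Cl)(CC)CC
Why: Silylation of the primary allylic alcohol; TES is the most labile silyl tier because C12 must be unmasked first after the ring contraction.

Step 16
Reactants: 22 the 12-silyloxy enoate
Product: 23 (1(10)E,4E,7(11)Z,8S)-chain 13-ol with O12 TES; O8 TBS; O14 TBDPS; O15 TBS; O6 PMB
Conditions: i-Bu2AlH, CH2Cl2, −78 °C; aq. potassium sodium tartrate
Reagents that add atoms: none
Why: 1,2-reduction of the enoate gives C13–OH; low temperature and a neutral work-up avoid silyl transfer between O12 and O13.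

Step 17
Reactants: 23 the chain 13-ol
Product: 25 (1(10)E,4E,7(11)E,8S)-chain 13-bromide with O12 TES; O8 TBS; O14 TBDPS; O15 TBS; O6 PMB, via allylic mesylate 24 (not isolated)
Conditions: MsCl, Et3N, THF, −40 °C; then LiBr, 0 °C
Reagents that add atoms: lithium bromide, [Li+].[Br-]
Why: Mesylation and SN2 displacement by bromide give the primary allylic bromide without the phosphine/halogen reagents that can attack a neighbouring TES ether.

Step 18
Reactants: 25 the chain 13-bromide
Product: 26 (1(10)E,4E,7(11)E,8S)-13-bromo chain 6-ol with O12 TES; O8 TBS; O14 TBDPS; O15 TBS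
Conditions: DDQ (1.3 equiv), CH2Cl2/pH 7 phosphate buffer, 0 °C
Reagents that add atoms: none
Why: Oxidative PMB cleavage under buffered conditions frees O6 while the four silyl ethers and the allylic bromide are left alone; 26 is used at once.

Step 19
Reactants: 26 the 13-bromo chain 6-ol
Product: 27 (3Z,5S,7E,11E)-5-[tert-butyl(dimethyl)silyl]oxy-11-{[tert-butyl(dimethyl)silyl]oxymethyl}-7-{[tert-butyl(diphenyl)silyl]oxymethyl}-3-[(triethylsilyl)oxymethyl]-1-oxacyclotrideca-3,7,11-triene (O6–C13 ether)
Conditions: NaH, THF, 50 °C, slow addition (final 2 mM)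
Reagents that add atoms: none
Why: Intramolecular Williamson etherification (13-exo-tet SN2 at the primary allylic bromide) closes the 13-membered diallylic ether, a ring size precedented for this closure; the C6 alkoxide is far from every silyl group, so no silyl transfer is expected.

Step 20
Reactants: 27 the 13-membered diallylic ether
Product: 29 (1(10)E,4E,6R,7S,8S)-8,15-bis[tert-butyl(dimethyl)silyloxy]-14-[tert-butyl(diphenyl)silyloxy]-12-(triethylsilyloxy)germacra-1(10),4,11(13)-trien-6-ol, via C6-lithiated ether 28 (not isolated)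
Conditions: n-BuLi, THF, −78 → −25 °C; aq. NH4Cl
Reagents that add atoms: none
Why: n-BuLi removes a proton from C6H2, the ring CH2 between O6 and the unsubstituted vinylic carbon C5, to give the α-oxy allyl anion 28; the C13H2 protons lie beside the fully substituted C11 and their anion could bond only to the fully substituted C4. C6 then bonds to C7 while the C7=C11 π bond moves to C11=C13 and O6–C13 breaks, a concerted suprafacial [2,3]-sigmatropic (Wittig) shift through a five-membered envelope of O6, C6, C7, C11 and C13. The closest known reaction type is the [2,3]-Wittig ring contraction of 13-membered diallylic ethers to ten-membered homoallylic alcohols bearing an isopropenyl-type group. The ten-membered carbocycle closes by transannular attack inside the 13-membered ring, so no dilution is needed, and O6, C13 and C11 leave the ring as the hydroxyl and the exocyclic alkene. The C6 configuration relative to C7 follows from the alkene geometry (C13 trans to C8, E-crotyl type) and the exo placement of C5 enforced by the ring tether, which gives the anti pair needed for the trans lactone. At C7, allylic 1,3-strain with the C12 arm holds H8 in the alkene plane, so the tether through C9 delivers C6 to the face opposite the C8 silyloxy group and (8S) is translated into (7S) in 29 (7R in the target after priority change). The step needs lithiation at C6 rather than at C13 or a silyloxymethyl group, and [2,3] rather than [1,2] shift; the open C6 position, bulky weakly coordinating silyl ethers with no acetal oxygens near C13, and a temperature below about −20 °C should secure this.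

Step 21
Reactants: 29 the ring-contracted dienol
Product: 30 (1(10)E,4E,6R,7S,8S)-8,15-bis(TBS-oxy)-14-(TBDPS-oxy)germacra-1(10),4,11(13)-triene-6,12-diol
Conditions: PPTS (cat.), MeOH/CH2Cl2, 0 °C
Reagents that add atoms: none
Why: Mild acid methanolysis removes the primary TES ether much faster than the primary or secondary TBS and the TBDPS ethers (known silyl lability order), unmasking only O12.

Step 22
Reactants: 30 the 6,12-diol
Product: 33 (1(10)E,4E,6R,7S,8S)-8,15-bis(TBS-oxy)-14-(TBDPS-oxy)germacra-1(10),4,11(13)-trien-12,6-olide, via hydroxy enal 31 (not isolated), via lactol 32 (not isolated)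
Conditions: TEMPO (cat.), PhI(OAc)2 (2.5 equiv), CH2Cl2, rt
Reagents that add atoms: none
Why: Oxoammonium (TEMPO) oxidation is selective for the primary allylic alcohol; the C12 aldehyde is trapped by O6 as the lactol, which is oxidised on to the α-methylene lactone (oxidative lactonisation). O8 is still silylated, so only the 6,12-lactone can form.

Step 23
Reactants: 33 the tris-silyl lactone
Product: 34 (1(10)E,4E,6R,7R,8S)-8,15-dihydroxy-14-(TBDPS-oxy)germacra-1(10),4,11(13)-trien-12,6-olide
Conditions: CSA (cat.), MeOH/CH2Cl2, 0 °C → rt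
Reagents that add atoms: none
Why: Acidic methanolysis cleaves both TBS ethers (primary allylic O15 fast, secondary O8 more slowly) while the far more acid-stable TBDPS ether on O14 should remain, keeping C14 masked until O8 is acylated.

Step 24
Reactants: 34 the 8,15-diol
Product: 35 (1(10)E,4E,6R,7R,8S)-15-acetoxy-8-hydroxy-14-(TBDPS-oxy)germacra-1(10),4,11(13)-trien-12,6-olide
Conditions: AcCl (1.1 equiv), 2,4,6-collidine, CH2Cl2, −78 °C
Reagents that add atoms: acetyl chloride, CC(=O)Cl
Why: Acetyl chloride with collidine at low temperature acetylates a primary alcohol in preference to a hindered secondary one, so O15 is acetylated and O8 is left free.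

Step 25
Reactants: 35 the 15-acetate 8-ol; 36 (S)-2-methylbutanoic acid
Product: 37 (1(10)E,4E,6R,7R,8S)-15-acetoxy-8-[(2S)-2-methylbutanoyloxy]-14-(TBDPS-oxy)germacra-1(10),4,11(13)-trien-12,6-olide
Conditions: DCC, DMAP (cat.), CH2Cl2, 0 °C → rt
Reagents that add atoms: none
Why: Steglich esterification of the secondary alcohol; an α-alkyl acid without an activating α-heteroatom should couple without loss of its configuration, and the mild base does not open or move the lactone.

Step 26
Reactants: 37 the 8-ester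
Product: 38 (1(10)E,4E,6R,7R,8S)-15-acetoxy-14-hydroxy-8-[(2S)-2-methylbutanoyloxy]germacra-1(10),4,11(13)-trien-12,6-olide
Conditions: HF·pyridine, pyridine, THF, 0 °C → rt
Reagents that add atoms: none
Why: Buffered fluoride cleaves the TBDPS ether under weakly acidic conditions that spare the acetate, the ester and the α-methylene lactone, which a basic fluoride source could attack.

Step 27
Reactants: 38 the 14-ol
Product: 39 (1(10)E,4E,6R,7R,8S)-15-acetoxy-8-[(2S)-2-methylbutanoyloxy]-14-oxogermacra-1(10),4,11(13)-trien-12,6-olide (target)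
Conditions: MnO2, CH2Cl2, rt
Reagents that add atoms: none
Why: MnO2 oxidises the primary allylic alcohol to the enal and nothing else; the enal has CHO cis to H1, the stable geometry, and O8 is already acylated so no hemiacetal can form.

## Compound list

1 | triethyl phosphonoacetate | CCOC(=O)CP(=O)(OCC)OCC | starting material
2 | 3-bromo-1,1-dimethoxypropane | COC(CCBr)OC | starting material
3 | ethyl 2-(diethoxyphosphoryl)-5,5-dimethoxypentanoate (racemic) | CCOC(=O)C(CCC(OC)OC)P(=O)(OCC)OCC | intermediate
4 | 2-[(4-methoxybenzyl)oxy]acetaldehyde | COc1ccc(COCC=O)cc1 | starting material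
5 | ethyl (2E)-2-(3,3-dimethoxypropyl)-4-[(4-methoxybenzyl)oxy]but-2-enoate | CCOC(=O)/C(CCC(OC)OC)=C/COCc1ccc(OC)cc1 | intermediate
6 | (2E)-2-(3,3-dimethoxypropyl)-4-[(4-methoxybenzyl)oxy]but-2-en-1-ol | OC/C(CCC(OC)OC)=C/COCc1ccc(OC)cc1 | intermediate
7 | tert-butyl{[(2E)-2-(3,3-dimethoxypropyl)-4-[(4-methoxybenzyl)oxy]but-2-en-1-yl]oxy}dimethylsilane | CC(C)(C)[Si](C)(C)OC/C(CCC(OC)OC)=C/COCc1ccc(OC)cc1 | intermediate
8 | (4E)-4-{[tert-butyl(dimethyl)silyl]oxymethyl}-6-[(4-methoxybenzyl)oxy]hex-4-enal | O=CCC/C(CO[Si](C)(C)C(C)(C)C)=C\COCc1ccc(OC)cc1 | intermediate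
9 | (R)-glycidol | OC[C@@H]1CO1 | starting material
10 | (2S)-2-{[(3,4-dimethoxybenzyl)oxy]methyl}oxirane | COc1ccc(COC[C@@H]2CO2)cc1OC | intermediate
11 | diethyl [(5S)-5-{[(3,4-dimethoxybenzyl)oxy]methyl}-2-oxooxolan-3-yl]phosphonate (both C3 epimers) | CCOP(=O)(OCC)C1C[C@@H](COCc2ccc(OC)c(OC)c2)OC1=O | intermediate
12 | (3E,5S)-3-[(4E)-4-{[tert-butyl(dimethyl)silyl]oxymethyl}-6-[(4-methoxybenzyl)oxy]hex-4-en-1-ylidene]-5-{[(3,4-dimethoxybenzyl)oxy]methyl}oxolan-2-one | O=C1O[C@H](COCc2ccc(OC)c(OC)c2)C/C1=C\CC/C(CO[Si](C)(C)C(C)(C)C)=C\COCc3ccc(OC)cc3 | intermediate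
13 | (1(10)E,4E,8S)-chain 8,14-diol; O7 DMB, O6 PMB, O15 TBS | OC/C(C[C@H](O)COCc2ccc(OC)c(OC)c2)=C/CC/C(CO[Si](C)(C)C(C)(C)C)=C\COCc3ccc(OC)cc3 | intermediate
14 | (1(10)E,4E,8S)-chain 8-ol; O14 TBDPS, O7 DMB, O6 PMB, O15 TBS | CC(C)(C)[Si](c1ccccc1)(c1ccccc1)OC/C(C[C@H](O)COCc2ccc(OC)c(OC)c2)=C/CC/C(CO[Si](C)(C)C(C)(C)C)=C\COCc3ccc(OC)cc3 | intermediate (not isolated)
15 | (1(10)E,4E,8S)-chain; O14 TBDPS, O8 TBS, O15 TBS, O7 DMB, O6 PMB | CC(C)(C)[Si](c1ccccc1)(c1ccccc1)OC/C(C[C@H](O[Si](C)(C)C(C)(C)C)COCc2ccc(OC)c(OC)c2)=C/CC/C(CO[Si](C)(C)C(C)(C)C)=C\COCc3ccc(OC)cc3 | intermediate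
16 | (1(10)E,4E,8S)-chain 7-ol; O8 TBS, O14 TBDPS, O15 TBS, O6 PMB | CC(C)(C)[Si](c1ccccc1)(c1ccccc1)OC/C(C[C@H](O[Si](C)(C)C(C)(C)C)CO)=C/CC/C(CO[Si](C)(C)C(C)(C)C)=C\COCc2ccc(OC)cc2 | intermediate
17 | (1(10)E,4E,8S)-chain 7-al; O8 TBS, O14 TBDPS, O15 TBS, O6 PMB | CC(C)(C)[Si](c1ccccc1)(c1ccccc1)OC/C(C[C@H](O[Si](C)(C)C(C)(C)C)C=O)=C/CC/C(CO[Si](C)(C)C(C)(C)C)=C\COCc2ccc(OC)cc2 | intermediate
18 | ethyl (triphenylphosphoranylidene)acetate | CCOC(=O)C=P(c1ccccc1)(c1ccccc1)c1ccccc1 | starting material
19 | ethyl ester of the (1(10)E,4E,7(11)Z,8S)-11-iodo chain enoate (C13 = ester carbon, I cis to C8); O8 TBS, O14 TBDPS, O15 TBS, O6 PMB | CCOC(=O)/C(I)=C/[C@@H](O[Si](C)(C)C(C)(C)C)C/C(CO[Si](c1ccccc1)(c1ccccc1)C(C)(C)C)=C\CC/C(CO[Si](C)(C)C(C)(C)C)=C\COCc2ccc(OC)cc2 | intermediate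
20 | (tributylstannyl)methanol | CCCC[Sn](CO)(CCCC)CCCC | starting material
21 | ethyl ester of the (1(10)E,4E,7(11)E,8S)-chain enoate with C12 as CH2OH cis to C8; O8 TBS, O14 TBDPS, O15 TBS, O6 PMB | CCOC(=O)/C(CO)=C/[C@@H](O[Si](C)(C)C(C)(C)C)C/C(CO[Si](c1ccccc1)(c1ccccc1)C(C)(C)C)=C\CC/C(CO[Si](C)(C)C(C)(C)C)=C\COCc2ccc(OC)cc2 | intermediate
22 | ethyl ester of the (1(10)E,4E,7(11)E,8S)-chain enoate; O12 TES, O8 TBS, O14 TBDPS, O15 TBS, O6 PMB | CCOC(=O)/C(CO[Si](CC)(CC)CC)=C/[C@@H](O[Si](C)(C)C(C)(C)C)C/C(CO[Si](c1ccccc1)(c1ccccc1)C(C)(C)C)=C\CC/C(CO[Si](C)(C)C(C)(C)C)=C\COCc2ccc(OC)cc2 | intermediate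
23 | (1(10)E,4E,7(11)Z,8S)-chain 13-ol; O12 TES, O8 TBS, O14 TBDPS, O15 TBS, O6 PMB | OC/C(CO[Si](CC)(CC)CC)=C/[C@@H](O[Si](C)(C)C(C)(C)C)C/C(CO[Si](c1ccccc1)(c1ccccc1)C(C)(C)C)=C\CC/C(CO[Si](C)(C)C(C)(C)C)=C\COCc2ccc(OC)cc2 | intermediate
24 | (1(10)E,4E,7(11)E,8S)-chain 13-methanesulfonate; protecting groups as in 23 | CS(=O)(=O)OC/C(CO[Si](CC)(CC)CC)=C/[C@@H](O[Si](C)(C)C(C)(C)C)C/C(CO[Si](c1ccccc1)(c1ccccc1)C(C)(C)C)=C\CC/C(CO[Si](C)(C)C(C)(C)C)=C\COCc2ccc(OC)cc2 | intermediate (not isolated)
25 | (1(10)E,4E,7(11)E,8S)-chain 13-bromide; O12 TES, O8 TBS, O14 TBDPS, O15 TBS, O6 PMB | BrC/C(CO[Si](CC)(CC)CC)=C/[C@@H](O[Si](C)(C)C(C)(C)C)C/C(CO[Si](c1ccccc1)(c1ccccc1)C(C)(C)C)=C\CC/C(CO[Si](C)(C)C(C)(C)C)=C\COCc2ccc(OC)cc2 | intermediate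
26 | (1(10)E,4E,7(11)E,8S)-13-bromo chain 6-ol; O12 TES, O8 TBS, O14 TBDPS, O15 TBS | BrC/C(CO[Si](CC)(CC)CC)=C/[C@@H](O[Si](C)(C)C(C)(C)C)C/C(CO[Si](c1ccccc1)(c1ccccc1)C(C)(C)C)=C\CC/C(CO[Si](C)(C)C(C)(C)C)=C\CO | intermediate
27 | (3Z,5S,7E,11E)-5-[tert-butyl(dimethyl)silyl]oxy-11-{[tert-butyl(dimethyl)silyl]oxymethyl}-7-{[tert-butyl(diphenyl)silyl]oxymethyl}-3-[(triethylsilyl)oxymethyl]-1-oxacyclotrideca-3,7,11-triene (13-membered O6–C13 ether) | O1C/C(CO[Si](CC)(CC)CC)=C/[C@@H](O[Si](C)(C)C(C)(C)C)C/C(CO[Si](c2ccccc2)(c2ccccc2)C(C)(C)C)=C\CC/C(CO[Si](C)(C)C(C)(C)C)=C\C1 | intermediate (precursor of the key step)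
28 | C6-lithiated form of 27 (C6 configuration not defined) | O1C/C(CO[Si](CC)(CC)CC)=C/[C@@H](O[Si](C)(C)C(C)(C)C)C/C(CO[Si](c2ccccc2)(c2ccccc2)C(C)(C)C)=C\CC/C(CO[Si](C)(C)C(C)(C)C)=C\C1[Li] | intermediate (not isolated)
29 | (1(10)E,4E,6R,7S,8S)-8,15-bis[tert-butyl(dimethyl)silyloxy]-14-[tert-butyl(diphenyl)silyloxy]-12-(triethylsilyloxy)germacra-1(10),4,11(13)-trien-6-ol | C=C(CO[Si](CC)(CC)CC)[C@H]1[C@H](O)/C=C(/CO[Si](C)(C)C(C)(C)C)CC/C=C(/CO[Si](c2ccccc2)(c2ccccc2)C(C)(C)C)C[C@@H]1O[Si](C)(C)C(C)(C)C | intermediate (product of the key step)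
30 | (1(10)E,4E,6R,7S,8S)-8,15-bis(TBS-oxy)-14-(TBDPS-oxy)germacra-1(10),4,11(13)-triene-6,12-diol | C=C(CO)[C@H]1[C@H](O)/C=C(/CO[Si](C)(C)C(C)(C)C)CC/C=C(/CO[Si](c2ccccc2)(c2ccccc2)C(C)(C)C)C[C@@H]1O[Si](C)(C)C(C)(C)C | intermediate
31 | (1(10)E,4E,6R,7S,8S)-6-hydroxy-8,15-bis(TBS-oxy)-14-(TBDPS-oxy)germacra-1(10),4,11(13)-trien-12-al | C=C(C=O)[C@H]1[C@H](O)/C=C(/CO[Si](C)(C)C(C)(C)C)CC/C=C(/CO[Si](c2ccccc2)(c2ccccc2)C(C)(C)C)C[C@@H]1O[Si](C)(C)C(C)(C)C | intermediate (not isolated)
32 | 12,6-lactol of 31 (C12 epimers) | C=C1C(O)O[C@@H]2/C=C(/CO[Si](C)(C)C(C)(C)C)CC/C=C(/CO[Si](c3ccccc3)(c3ccccc3)C(C)(C)C)C[C@H](O[Si](C)(C)C(C)(C)C)[C@@H]12 | intermediate (not isolated)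
33 | (1(10)E,4E,6R,7S,8S)-8,15-bis(TBS-oxy)-14-(TBDPS-oxy)germacra-1(10),4,11(13)-trien-12,6-olide | C=C1C(=O)O[C@@H]2/C=C(/CO[Si](C)(C)C(C)(C)C)CC/C=C(/CO[Si](c3ccccc3)(c3ccccc3)C(C)(C)C)C[C@H](O[Si](C)(C)C(C)(C)C)[C@@H]12 | intermediate
34 | (1(10)E,4E,6R,7R,8S)-8,15-dihydroxy-14-(TBDPS-oxy)germacra-1(10),4,11(13)-trien-12,6-olide | C=C1C(=O)O[C@@H]2/C=C(/CO)CC/C=C(/CO[Si](c3ccccc3)(c3ccccc3)C(C)(C)C)C[C@H](O)[C@@H]12 | intermediate
35 | (1(10)E,4E,6R,7R,8S)-15-acetoxy-8-hydroxy-14-(TBDPS-oxy)germacra-1(10),4,11(13)-trien-12,6-olide | C=C1C(=O)O[C@@H]2/C=C(/COC(C)=O)CC/C=C(/CO[Si](c3ccccc3)(c3ccccc3)C(C)(C)C)C[C@H](O)[C@@H]12 | intermediate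
36 | (S)-2-methylbutanoic acid | CC[C@H](C)C(=O)O | starting material
37 | (1(10)E,4E,6R,7R,8S)-15-acetoxy-8-[(2S)-2-methylbutanoyloxy]-14-(TBDPS-oxy)germacra-1(10),4,11(13)-trien-12,6-olide | C=C1C(=O)O[C@@H]2/C=C(/COC(C)=O)CC/C=C(/CO[Si](c3ccccc3)(c3ccccc3)C(C)(C)C)C[C@H](OC(=O)[C@@H](C)CC)[C@@H]12 | intermediate
38 | (1(10)E,4E,6R,7R,8S)-15-acetoxy-14-hydroxy-8-[(2S)-2-methylbutanoyloxy]germacra-1(10),4,11(13)-trien-12,6-olide | C=C1C(=O)O[C@@H]2/C=C(/COC(C)=O)CC/C=C(/CO)C[C@H](OC(=O)[C@@H](C)CC)[C@@H]12 | intermediate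
39 | (1(10)E,4E,6R,7R,8S)-15-acetoxy-8-[(2S)-2-methylbutanoyloxy]-14-oxogermacra-1(10),4,11(13)-trien-12,6-olide | C=C1C(=O)O[C@@H]2/C=C(/COC(C)=O)CC/C=C(/C=O)C[C@H](OC(=O)[C@@H](C)CC)[C@@H]12 | target

## Step count and least certain steps

Total: 27 steps. Longest linear sequence: 25 steps (steps 1–5, then 8–27); steps 6–7 form the short branch.

Step 20 (key step). Lithiation may take place at C13H2 or at a silyloxymethyl CH2 (followed by silyl migration from oxygen to carbon) instead of at C6H2. A [1,2]-shift may compete on warming, and face selection at C7 by the C8 silyloxy group may be incomplete in the flexible 13-membered ring. Fallback: set out from 26 and oxidise its allylic C6 alcohol with MnO2 to the bromo enal F1. Treat F1 with CrCl2 (divalent chromium) in THF at high dilution. The allylchromium formed at C13 adds through its γ-carbon C7 to the C6 aldehyde (intramolecular Nozaki–Hiyama–Kishi allylation, chair transition state, anti-selective). This forms C6–C7, the C11=C13 methylene and the C6 hydroxyl, and rejoins the route at 29.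

Step 19. Intermolecular etherification (oligomers), elimination or SN2′ attack at the 2-substituted allylic bromide may outrun the 13-membered closure. Fallback with the roles of the two ends reversed: set out from 22 and cleave the PMB ether with DDQ to the 6-hydroxy enoate F2. Convert the allylic alcohol into the chloride F3 (N-chlorosuccinimide/Me2S). Reduce the ester with i-Bu2AlH at −78 °C to the 6-chloro 13-ol F4. Cyclise F4 as its magnesium alkoxide (EtMgBr, THF, reflux, high dilution), the covalent Mg–O bond being chosen to suppress silyl transfer from O12. This rejoins the route at 27.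

Step 11. Oxidative cleavage may not discriminate well enough between the DMB and PMB ethers, so that O6 is unmasked as well. Fallback with an acid-labile group on O7: set out from 9 and tritylate (Ph3CCl, Et3N) to (S)-trityl glycidyl ether F5. Carry it through the chemistry of steps 7–10: phosphono lactone F6, alkylidene lactone F7 (with 8), diol F8, bis-silyl ether F9. Then remove the trityl group with formic acid/ether at rt for a few minutes, which should spare TBS, TBDPS and PMB ethers. This rejoins the route at 16.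

Step 14. Transfer of the sp3 hydroxymethyl group from tin may be slow, so that reduction of the iodide or erosion of alkene geometry at the α-palladated acrylate competes. Fallback: set out from 17 and olefinate with the α-(silyloxymethyl) phosphonoacetate ethyl 2-(diethoxyphosphoryl)-3-[(triethylsilyl)oxy]propanoate F10 (NaH, THF). F10 would be made from 1 by hydroxymethylation with formaldehyde and silylation. The ester should again fall trans to C8, so the product is 22. This is two steps shorter but its geometry is less assured.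

Step 23. During the prolonged acid treatment needed for the hindered O8 silyl ether, the freed C8 hydroxyl may attack the lactone carbonyl (drift to the 8,12-lactone) or the allylic TBDPS ether may be partly lost. Fallback in stages: set out from 33 and remove only the primary O15 TBS group with HF·pyridine/pyridine at 0 °C to give the 15-ol F11. Acetylate it (Ac2O, pyridine) to the 15-acetate F12. Then remove the O8 TBS group briefly with aqueous HF in MeCN at 0 °C. This rejoins the route at 35.

## Further compounds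

F1 | step 20 | (1(10)E,4E,7(11)E,8S)-13-bromo chain 6-al; O12 TES, O8 TBS, O14 TBDPS, O15 TBS | BrC/C(CO[Si](CC)(CC)CC)=C/[C@@H](O[Si](C)(C)C(C)(C)C)C/C(CO[Si](c1ccccc1)(c1ccccc1)C(C)(C)C)=C\CC/C(CO[Si](C)(C)C(C)(C)C)=C\C=O
F2 | step 19 | ethyl ester of the (1(10)E,4E,7(11)E,8S)-6-hydroxy chain enoate; O12 TES, O8 TBS, O14 TBDPS, O15 TBS | CCOC(=O)/C(CO[Si](CC)(CC)CC)=C/[C@@H](O[Si](C)(C)C(C)(C)C)C/C(CO[Si](c1ccccc1)(c1ccccc1)C(C)(C)C)=C\CC/C(CO[Si](C)(C)C(C)(C)C)=C\CO
F3 | step 19 | ethyl ester of the (1(10)E,4E,7(11)E,8S)-6-chloro chain enoate; protecting groups as in F2 | CCOC(=O)/C(CO[Si](CC)(CC)CC)=C/[C@@H](O[Si](C)(C)C(C)(C)C)C/C(CO[Si](c1ccccc1)(c1ccccc1)C(C)(C)C)=C\CC/C(CO[Si](C)(C)C(C)(C)C)=C\CCl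
F4 | step 19 | (1(10)E,4E,7(11)Z,8S)-6-chloro chain 13-ol; O12 TES, O8 TBS, O14 TBDPS, O15 TBS | OC/C(CO[Si](CC)(CC)CC)=C/[C@@H](O[Si](C)(C)C(C)(C)C)C/C(CO[Si](c1ccccc1)(c1ccccc1)C(C)(C)C)=C\CC/C(CO[Si](C)(C)C(C)(C)C)=C\CCl
F5 | step 11 | (2S)-2-[(trityloxy)methyl]oxirane | C(OC[C@@H]1CO1)(c1ccccc1)(c1ccccc1)c1ccccc1
F6 | step 11 | diethyl [(5S)-2-oxo-5-[(trityloxy)methyl]oxolan-3-yl]phosphonate (C3 epimers) | CCOP(=O)(OCC)C1C[C@@H](COC(c2ccccc2)(c2ccccc2)c2ccccc2)OC1=O
F7 | step 11 | (3E,5S)-3-[(4E)-4-{[tert-butyl(dimethyl)silyl]oxymethyl}-6-[(4-methoxybenzyl)oxy]hex-4-en-1-ylidene]-5-[(trityloxy)methyl]oxolan-2-one | O=C1O[C@H](COC(c2ccccc2)(c2ccccc2)c2ccccc2)C/C1=C\CC/C(CO[Si](C)(C)C(C)(C)C)=C\COCc3ccc(OC)cc3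
F8 | step 11 | (1(10)E,4E,8S)-chain 8,14-diol; O7 trityl, O6 PMB, O15 TBS | OC/C(C[C@H](O)COC(c2ccccc2)(c2ccccc2)c2ccccc2)=C/CC/C(CO[Si](C)(C)C(C)(C)C)=C\COCc3ccc(OC)cc3
F9 | step 11 | (1(10)E,4E,8S)-chain; O14 TBDPS, O8 TBS, O15 TBS, O7 trityl, O6 PMB | CC(C)(C)[Si](c1ccccc1)(c1ccccc1)OC/C(C[C@H](O[Si](C)(C)C(C)(C)C)COC(c2ccccc2)(c2ccccc2)c2ccccc2)=C/CC/C(CO[Si](C)(C)C(C)(C)C)=C\COCc3ccc(OC)cc3
F10 | step 14 | ethyl 2-(diethoxyphosphoryl)-3-[(triethylsilyl)oxy]propanoate | CCOC(=O)C(CO[Si](CC)(CC)CC)P(=O)(OCC)OCC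
F11 | step 23 | (1(10)E,4E,6R,7S,8S)-15-hydroxy-8-(TBS-oxy)-14-(TBDPS-oxy)germacra-1(10),4,11(13)-trien-12,6-olide | C=C1C(=O)O[C@@H]2/C=C(/CO)CC/C=C(/CO[Si](c3ccccc3)(c3ccccc3)C(C)(C)C)C[C@H](O[Si](C)(C)C(C)(C)C)[C@@H]12
F12 | step 23 | (1(10)E,4E,6R,7S,8S)-15-acetoxy-8-(TBS-oxy)-14-(TBDPS-oxy)germacra-1(10),4,11(13)-trien-12,6-olide | C=C1C(=O)O[C@@H]2/C=C(/COC(C)=O)CC/C=C(/CO[Si](c3ccccc3)(c3ccccc3)C(C)(C)C)C[C@H](O[Si](C)(C)C(C)(C)C)[C@@H]12
A1 | alternative 1 | methyl 3-[tert-butyl(dimethyl)silyl]oxy-4-{2-[tert-butyl(dimethyl)silyl]oxyethyl}-6-methyl-1,2,3,4,5,8-hexahydronaphthalene-1-carboxylate | COC(=O)C1C[C@H](O[Si](C)(C)C(C)(C)C)[C@@H](CCO[Si](C)(C)C(C)(C)C)C2=C1CC=C(C)C2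
A2 | alternative 1 | ten-membered 1,6-diketone (germacrane locants: C1 and C6 ketones, cis C3=C4 with C4 methyl, C10 methyl ester, C8 OTBS, C7 CH2CH2OTBS) | COC(=O)C1C[C@H](O[Si](C)(C)C(C)(C)C)[C@@H](CCO[Si](C)(C)C(C)(C)C)C(=O)C/C(C)=C\CC1=O
A3 | alternative 2 | 3-(bromomethyl)butenolide with the C5–C8 chain on C6 (C15 acetate, C14 OTBS, C8 aldehyde) | O=C1O[C@H](/C=C(/COC(C)=O)CC/C=C(/CO[Si](C)(C)C(C)(C)C)CC=O)C=C1CBr
A4 | alternative 2 | 8-hydroxy germacranolide with α-methylene lactone, C15 acetate and C14 OTBS | C=C1C(=O)O[C@@H]2/C=C(/COC(C)=O)CC/C=C(/CO[Si](C)(C)C(C)(C)C)C[C@H](O)[C@@H]12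
A5 | alternative 3 | γ-lactone with C5 aldehyde on C6 and the C8–C4 chain on C7 ending in the allyl phosphonoacetate (C8 OTBS, C14 OTBDPS) | O=C1C[C@H]([C@@H](O[Si](C)(C)C(C)(C)C)C/C(CO[Si](c2ccccc2)(c2ccccc2)C(C)(C)C)=C\CCC(C(=O)OCC=C)P(=O)(OCC)OCC)[C@@H](C=O)O1
A6 | alternative 3 | ten-membered diene lactone with C15 allyl ester, C8 OTBS and C14 OTBDPS | O=C1O[C@@H]2/C=C(/C(=O)OCC=C)CC/C=C(/CO[Si](c3ccccc3)(c3ccccc3)C(C)(C)C)C[C@H](O[Si](C)(C)C(C)(C)C)[C@H]2C1
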